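The tetrahydrofuran ring (O1, C2 aryl, C3 CH2OH, C4 arylmethyl, C5) is disconnected at C3–C4 and at the exocyclic CH2–aryl bond. The feature exploited is that C3 with its CH2OH is a reductively opened oxirane, while C5, C4 and the benzylic CH2 are an allyl group on O1. One titanium/nickel radical cascade opens the oxirane, closes the ring 5-exo and arylates the primary radical left outside the ring, setting C3 and C4 from C2. The precursor is the O-allyl ether of an enantioenriched aryl(oxiranyl)methanol. Phenols are masked as silyl ethers, so that no final hydrogenolysis endangers the benzylic C2–O1 bond.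

Key step: step 6

Remark on the chemistry: the titanium–tartrate resolution delivers the anti (erythro) epoxy alcohol, so in 6 and 8 the carbinol carbon is R and the oxirane carbon is S. The R,R compound would be the syn epimer, which this chemistry does not favour but which would give the same radical. The carbinol carbon keeps its spatial arrangement throughout and is called S in 14 and 15 only because the CIP ranking of its neighbours changes.

Step 1
Reactants: 1 syringaldehyde
Product: 2 4-[(tert-butyldimethylsilyl)oxy]-3,5-dimethoxybenzaldehyde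
Conditions: TBSCl (1.2 equiv), imidazole (2.5 equiv), DMF, rt
Reagents that add atoms: tert-butyldimethylsilyl chloride, CC(C)(C)[Si](C)(C)Cl
Why: Imidazole-promoted O-silylation of the acidic phenol masks it for the Grignard, titanium and nickel steps with a group that fluoride later removes without any reductive conditions.

Step 2
Reactants: 2 4-[(tert-butyldimethylsilyl)oxy]-3,5-dimethoxybenzaldehyde; 3 vinylmagnesium bromide
Product: 5 rac-1-{4-[(tert-butyldimethylsilyl)oxy]-3,5-dimethoxyphenyl}prop-2-en-1-ol, via bromomagnesium alkoxide 4 (not isolated)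
Conditions: 3 (1.3 equiv), THF, −78 to 0 °C; sat. aq. NH4Cl
Reagents that add atoms: none
Why: Grignard 1,2-addition to a non-enolisable benzaldehyde is fast at low temperature, leaves the aryl silyl ether intact and creates the future C2 carbinol centre as a racemate that step 3 resolves.

Step 3
Reactants: 5 rac-1-{4-[(tert-butyldimethylsilyl)oxy]-3,5-dimethoxyphenyl}prop-2-en-1-ol
Product: 6 (R)-{4-[(tert-butyldimethylsilyl)oxy]-3,5-dimethoxyphenyl}[(S)-oxiran-2-yl]methanol (anti epoxy alcohol)
Conditions: Ti(OiPr)4 (0.2 equiv), D-(−)-diisopropyl tartrate [(2S,3S), 0.26 equiv], anhydrous t-BuOOH (0.45 equiv), 4 Å MS, CH2Cl2, −20 °C; 10% aq. tartaric acid; chromatography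
Reagents that add atoms: tert-butyl hydroperoxide, CC(C)(C)OO
Why: Sharpless kinetic resolution (titanium–tartrate asymmetric epoxidation): with D-(−)-DIPT the (S)-alcohol is the fast-reacting enantiomer and is epoxidised anti-selectively, so with the oxidant kept below half an equivalent 6 should carry the future C2 configuration in high enantiomeric purity, the unreacted (R)-alcohol and any syn epoxide (which stems mainly from the slow enantiomer) being removed by chromatography.

Step 4
Reactants: 6 (R)-{4-[(tert-butyldimethylsilyl)oxy]-3,5-dimethoxyphenyl}[(S)-oxiran-2-yl]methanol; 7 allyl bromide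
Product: 8 (S)-2-[(R)-(allyloxy){4-[(tert-butyldimethylsilyl)oxy]-3,5-dimethoxyphenyl}methyl]oxirane
Conditions: 7 (5 equiv), Ag2O (2 equiv), 4 Å MS, CH2Cl2, rt, dark
Reagents that add atoms: none
Why: Silver-oxide-promoted Williamson-type etherification alkylates the hydroxyl group without a free alkoxide, which avoids Payne rearrangement, epoxide opening and silyl migration and touches no stereocentre.

Step 5
Reactants: 9 4-bromo-2,6-dimethoxyphenol
Product: 10 (4-bromo-2,6-dimethoxyphenoxy)(tert-butyl)dimethylsilane
Conditions: TBSCl (1.2 equiv), imidazole (2.5 equiv), DMF, rt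
Reagents that add atoms: tert-butyldimethylsilyl chloride, CC(C)(C)[Si](C)(C)Cl
Why: The same imidazole-promoted O-silylation as in step 1 gives an aryl bromide whose C–Br bond has two free ortho positions for oxidative addition and whose phenol is unmasked together with the other one in step 7.

Step 6
Reactants: 8 (S)-2-[(R)-(allyloxy){4-[(tert-butyldimethylsilyl)oxy]-3,5-dimethoxyphenyl}methyl]oxirane; 10 (4-bromo-2,6-dimethoxyphenoxy)(tert-butyl)dimethylsilane
Product: 14 [(2S,3R,4R)-2-{4-[(tert-butyldimethylsilyl)oxy]-3,5-dimethoxyphenyl}-4-{4-[(tert-butyldimethylsilyl)oxy]-3,5-dimethoxybenzyl}tetrahydrofuran-3-yl]methanol, via C3 titanoxy radical 11 (not isolated), via cyclised primary radical 12 (not isolated), via titanium alkoxide 13 (not isolated)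
Conditions: NiBr2(dme) (15 mol %), 4,4'-di-tert-butyl-2,2'-bipyridine (18 mol %), Cp2TiCl2 (10 mol %), Mn powder (3 equiv), Et3N·HCl (1.3 equiv), 10 (1.5 equiv), DMPU, rt, slow addition of 8; aq. NH4Cl
Reagents that add atoms: none
Why: Proposed new method: Cp2TiCl (trivalent titanium, generated and recycled from Cp2TiCl2 by Mn and Et3N·HCl) cleaves the more substituted oxirane C–O bond of 8 homolytically to the planar β-titanoxy radical 11, which adds to the O-allyl alkene to give primary radical 12; an aryl–nickel bromide, formed from 10 and zerovalent nickel, captures 12, reductive elimination from trivalent nickel makes the CH2–aryl bond, and Et3N·HCl protonates alkoxide 13 to 14. The closest known reaction types are the titanocene-mediated reductive cyclisation of epoxy alkenes, the nickel/titanocene co-catalysed cross-electrophile arylation of epoxides and the nickel-catalysed reductive cyclisation–arylation of alkenyl halides, but their union in one cascade has not been shown. The tetrahydrofuran ring (O1–C2–C3–C4–C5) closes in the 5-exo-trig mode by C3–C4 bond formation. C3 is controlled by the resident C2 stereocentre, because in the chair-like transition state the C2 aryl group lies pseudo-equatorial and the titanoxymethyl group on the radical carbon turns to the opposite face (2,3-trans), whatever the oxirane configuration was. C4 is fixed in the same transition state, in which the alkene CH2 terminus points away from the C2 aryl group and so ends up cis to the titanoxymethyl group (2,4-trans, 3,4-cis). The step needs the right order of events, which the substrate secures since the unimolecular closure of a 3-oxa-5-hexenyl-type radical should outrun bimolecular capture by catalysts present in a few mol %, whereas 12 has no fast unimolecular exit and meets more aryl–nickel than trivalent titanium.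

Step 7
Reactants: 14 [(2S,3R,4R)-2-{4-[(tert-butyldimethylsilyl)oxy]-3,5-dimethoxyphenyl}-4-{4-[(tert-butyldimethylsilyl)oxy]-3,5-dimethoxybenzyl}tetrahydrofuran-3-yl]methanol
Product: 15 (+)-(7S,8R,8'R)-5,5'-dimethoxylariciresinol
Conditions: TBAF (2.5 equiv), AcOH (2.5 equiv), THF, 0 °C to rt
Reagents that add atoms: none
Why: Fluoride-induced cleavage of the two aryl silyl ethers, buffered with acetic acid so that no free phenoxide can open the C2–O1 bond through a quinone methide, touches neither the benzylic ether nor any stereocentre and should give 15.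

Compound list
1 | syringaldehyde | COc1cc(C=O)cc(OC)c1O | starting material
2 | 4-[(tert-butyldimethylsilyl)oxy]-3,5-dimethoxybenzaldehyde | COc1cc(C=O)cc(OC)c1O[Si](C)(C)C(C)(C)C | intermediate
3 | vinylmagnesium bromide | C=C[Mg]Br | starting material
4 | bromomagnesium alkoxide of 5 (racemic, not isolated) | C=CC(O[Mg]Br)c1cc(OC)c(O[Si](C)(C)C(C)(C)C)c(OC)c1 | intermediate
5 | rac-1-{4-[(tert-butyldimethylsilyl)oxy]-3,5-dimethoxyphenyl}prop-2-en-1-ol | C=CC(O)c1cc(OC)c(O[Si](C)(C)C(C)(C)C)c(OC)c1 | intermediate
6 | (R)-{4-[(tert-butyldimethylsilyl)oxy]-3,5-dimethoxyphenyl}[(S)-oxiran-2-yl]methanol | O[C@H](c1cc(OC)c(O[Si](C)(C)C(C)(C)C)c(OC)c1)[C@@H]1CO1 | intermediate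
7 | allyl bromide | C=CCBr | starting material
8 | (S)-2-[(R)-(allyloxy){4-[(tert-butyldimethylsilyl)oxy]-3,5-dimethoxyphenyl}methyl]oxirane | C=CCO[C@H](c1cc(OC)c(O[Si](C)(C)C(C)(C)C)c(OC)c1)[C@@H]1CO1 | intermediate
9 | 4-bromo-2,6-dimethoxyphenol | COc1cc(Br)cc(OC)c1O | starting material
10 | (4-bromo-2,6-dimethoxyphenoxy)(tert-butyl)dimethylsilane | COc1cc(Br)cc(OC)c1O[Si](C)(C)C(C)(C)C | intermediate
11 | secondary C3 radical from oxirane opening, CH2O bound to Cp2TiCl, C2 centre as in 8 (cyclopentadienyl rings drawn σ-bonded; not isolated) | C=CCO[C@H](c1cc(OC)c(O[Si](C)(C)C(C)(C)C)c(OC)c1)[CH]CO[Ti](Cl)(C2C=CC=C2)C3C=CC=C3 | intermediate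
12 | primary exocyclic CH2 radical on C4 of the closed 2,3-trans-3,4-cis tetrahydrofuran, CH2O bound to Cp2TiCl (not isolated) | [CH2][C@H]1CO[C@H](c2cc(OC)c(O[Si](C)(C)C(C)(C)C)c(OC)c2)[C@H]1CO[Ti](Cl)(C3C=CC=C3)C4C=CC=C4 | intermediate
13 | chlorotitanocene alkoxide of 14 (not isolated) | COc1cc(C[C@H]2CO[C@H](c3cc(OC)c(O[Si](C)(C)C(C)(C)C)c(OC)c3)[C@H]2CO[Ti](Cl)(C4C=CC=C4)C5C=CC=C5)cc(OC)c1O[Si](C)(C)C(C)(C)C | intermediate
14 | [(2S,3R,4R)-2-{4-[(tert-butyldimethylsilyl)oxy]-3,5-dimethoxyphenyl}-4-{4-[(tert-butyldimethylsilyl)oxy]-3,5-dimethoxybenzyl}tetrahydrofuran-3-yl]methanol | COc1cc(C[C@H]2CO[C@H](c3cc(OC)c(O[Si](C)(C)C(C)(C)C)c(OC)c3)[C@H]2CO)cc(OC)c1O[Si](C)(C)C(C)(C)C | intermediate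
15 | (+)-(7S,8R,8'R)-5,5'-dimethoxylariciresinol, 4-{[(3R,4R,5S)-5-(4-hydroxy-3,5-dimethoxyphenyl)-4-(hydroxymethyl)tetrahydrofuran-3-yl]methyl}-2,6-dimethoxyphenol | COc1cc(C[C@H]2CO[C@H](c3cc(OC)c(O)c(OC)c3)[C@H]2CO)cc(OC)c1O | target

Total step count: 7. Longest linear sequence: 6 (steps 1, 2, 3, 4, 6, 7); step 5 is a one-step side branch.

Steps most likely to fail

1. Step 6.
- **What may go wrong:**
  - The cascade may lose its order of events. Nickel or titanium may intercept the C3 radical before ring closure, or reduction and hydrogen abstraction may overtake arylation of the primary radical.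
  - Halide may open the oxirane at its CH2 end.
  - The aryl bromide may homocouple.
  - Facial control at C4 may be weak.
- **Fallback (known chemistry):** it sets out from 8, with 2 as the source of the second ring, and returns at 14. The aryl group is placed on the alkene before the radical step.
  - Wittig methylenation of 2 (MePPh3Br, KOt-Bu, THF) gives tert-butyl(2,6-dimethoxy-4-vinylphenoxy)dimethylsilane F1.
  - Olefin cross-metathesis of 8 with excess F1 (second-generation Grubbs catalyst, CH2Cl2, 40 °C) gives (S)-2-[(R)-{4-[(tert-butyldimethylsilyl)oxy]-3,5-dimethoxyphenyl}({(E)-3-{4-[(tert-butyldimethylsilyl)oxy]-3,5-dimethoxyphenyl}allyl}oxy)methyl]oxirane F2.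
  - Stoichiometric Cp2TiCl (Cp2TiCl2, Zn dust, THF, rt) then effects the established reductive epoxide–alkene radical cyclisation. The benzylic radical formed after 5-exo closure is reduced by a second equivalent of Cp2TiCl and protonated on mildly acidic work-up. This should give 14 with the same 2,3-trans-3,4-cis preference.

2. Step 3.
- **What may go wrong:**
  - The rate difference between the enantiomers may be too small for a product of high enantiomeric purity.
  - The terminal alkene may be epoxidised slowly.
  - Titanium-bound alkoxides may open the terminal epoxide during a long reaction.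
- **Fallback:** it sets out from 5 and returns at 6. Resolution and epoxidation are separated.
  - Lipase-catalysed transesterification (immobilised Candida antarctica lipase B, vinyl acetate, MTBE, 30 °C) follows the usual enantiopreference of this enzyme for aryl carbinols. It should acylate the unwanted enantiomer to (R)-1-{4-[(tert-butyldimethylsilyl)oxy]-3,5-dimethoxyphenyl}allyl acetate F4.
  - It leaves (S)-1-{4-[(tert-butyldimethylsilyl)oxy]-3,5-dimethoxyphenyl}prop-2-en-1-ol F3, which is carried slightly past half conversion and separated.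
  - F3 is then epoxidised in the matched sense (Ti(OiPr)4, D-(−)-DIPT, t-BuOOH, 4 Å MS, CH2Cl2, −20 °C), where titanium only has to deliver oxygen and not to discriminate enantiomers, giving 6.

3. Step 4.
- **What may go wrong:**
  - Alkylation of the hindered secondary benzylic hydroxyl group on silver oxide may stall.
  - Forcing it may bring on epoxide migration or opening.
- **Fallback:** it sets out from 6 and returns at 8. The allyl group is delivered intramolecularly from a carbonate.
  - Acylation with allyl chloroformate (pyridine, CH2Cl2, 0 °C) gives allyl (R)-{4-[(tert-butyldimethylsilyl)oxy]-3,5-dimethoxyphenyl}[(S)-oxiran-2-yl]methyl carbonate F5.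
  - Tsuji–Trost-type decarboxylative O-allylation (Pd(PPh3)4 cat., THF, 50 °C) ionises the allyl carbonate and loses CO2. The alkoxide then recombines with the π-allyl–palladium cation within the ion pair under neutral conditions to give 8.

Further compounds
F1 | step 6 | tert-butyl(2,6-dimethoxy-4-vinylphenoxy)dimethylsilane | C=Cc1cc(OC)c(O[Si](C)(C)C(C)(C)C)c(OC)c1
F2 | step 6 | (S)-2-[(R)-{4-[(tert-butyldimethylsilyl)oxy]-3,5-dimethoxyphenyl}({(E)-3-{4-[(tert-butyldimethylsilyl)oxy]-3,5-dimethoxyphenyl}allyl}oxy)methyl]oxirane | COc1cc(/C=C/CO[C@H](c2cc(OC)c(O[Si](C)(C)C(C)(C)C)c(OC)c2)[C@@H]2CO2)cc(OC)c1O[Si](C)(C)C(C)(C)C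
F3 | step 3 | (S)-1-{4-[(tert-butyldimethylsilyl)oxy]-3,5-dimethoxyphenyl}prop-2-en-1-ol | O[C@H](c1cc(OC)c(O[Si](C)(C)C(C)(C)C)c(OC)c1)C=C
F4 | step 3 | (R)-1-{4-[(tert-butyldimethylsilyl)oxy]-3,5-dimethoxyphenyl}allyl acetate | CC(=O)O[C@@H](c1cc(OC)c(O[Si](C)(C)C(C)(C)C)c(OC)c1)C=C
F5 | step 4 | allyl (R)-{4-[(tert-butyldimethylsilyl)oxy]-3,5-dimethoxyphenyl}[(S)-oxiran-2-yl]methyl carbonate | C=CCOC(=O)O[C@H](c1cc(OC)c(O[Si](C)(C)C(C)(C)C)c(OC)c1)[C@@H]1CO1
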